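If substrate can attack its own target, the reckoning can start from the level of target at which that loss matches formation.

    substrate ⇌ intermediate + leaving ligand (K1 = 3.1 × 10⁻⁶ M, k1 = 0.013 /s)
    reagent + intermediate → target (k2 = 360 /M/s)
    substrate + target → side product (k3 = 1.2 /M/s)
    leaving ligand → by-product carried off (k4 = 0.0065 /s)

| flask | substrate | reagent | time | remark |
|---|---|---|---|---|
| delta | 0.010 M | 0.0150 M (fed, over 2.5 min) | 6.0 min | all else is in the flask from the start; the feed brings no volume worth counting |
| beta | 0.010 M | 0.0150 M | 6.0 min | everything together at the start |
| theta | 0.010 M (fed, over 2.5 min) | 0.0150 M | 6.0 min | all else is in the flask from the start; the feed brings no volume worth counting |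
| epsilon | 0.010 M (in portions, 5, over 2.5 min) | 0.0150 M | 6.0 min | first portion at the start, last at 2.5 min |

- the flask that comes out highest in amount of side product, in percent of the substrate charged, or "all alike" when all lie within 1.5 percentage points (delta / beta / theta / epsilon / all alike)
- side product at the end, in percent of the substrate charged, delta
- side product at the end, in percent of the substrate charged, beta
- side product at the end, in percent of the substrate charged, theta
- side product at the end, in percent of the substrate charged, epsilon

- in percentages every species weighs as the substrate in it: one side product counts as two
- run time (delta): 6.0 min

Beta and theta carry the same charges: beta holds its whole substrate charge from the start, while theta receives it over 2.5 min. Reagent is frozen at 0.0117 M, its charge less a third of the substrate charge, so capture of intermediate runs at 4.20 /s. Capture alone then gives intermediate a life of about 0.238 s, far shorter than the 76.9 s that the forward step gives a substrate molecule, so intermediate is taken at steady state. Its return with leaving ligand has the constant 4190 /M/s, and c(leaving ligand) is taken equal to c(target), which supposes that the ligand lost to by-product matches the target consumed by substrate.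

Substrate makes target at 0.013 /s times the captured share and loses it at 1.2 /M/s times c(target), and both rates carry c(substrate). The balance therefore falls at 0.00283 M, the target ceiling, the c(target) at which formation and consumption of target are equal whatever c(substrate) is. That is 28.3% of the charge, an estimate and not a bound, with a captured share of 26.2%, since return runs faster than capture.

At the ceiling, each turn costs two substrates and ends in side product, so substrate decays pseudo-first-order at 0.408 /min. Beta is reckoned on this clock from the start, its early loss at 0.013 /s being faster, which leaves 8.66% substrate and 63.0% side product. Theta's feed gives its substrate a later start, which leaves 15.1% substrate and 56.6% side product. The reckoned gap of 6.4 percentage points exceeds the margin of 1.5 points, so this reckoning puts beta above theta. Epsilon's 5 portions span the same time as theta's feed and are reckoned with theta. Delta holds its substrate from the start while its reagent is still arriving, and this reckoning puts no number on it.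

The forecast gives 60% for delta, 63% for beta, 57% for theta and 59% for epsilon, with beta highest, on the ground that “target forms slowly and sits alongside unreacted substrate”.

The simulation gives 61.8% for delta, 64.4% for beta, 58.6% for theta and 58.3% for epsilon, with beta highest. Substrate remaining at 6.00 min stands at 7.91% in beta and 13.9% in theta. Epsilon read at 15 min has its substrate down to 0.0369%, so the target ceiling puts its side product at 71.7%, and that flask holds 69.4% beside 30.5% target.

The constants were drawn at random within sensible limits; no experiment stands behind them.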